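Time came first. The alpha run was read up to 20.0 min, while the new flasks stand for 1.5 h, which is 4.50 times as long, and alpha's substrate fell by just 2.6 percentage points between its last two readings. So I took the first step, substrate with partner, as finished in the new flasks and reckoned with what it leaves free.

| flask | substrate | partner | remark | time |
|---|---|---|---|---|
| alpha | 0.15 M | 0.060 M | run made earlier |  |
| south | 0.10 M | 0.0600 M |  | 1.5 h |
| south-east | 0.10 M | 0.120 M |  | 1.5 h |
| west | 0.10 M | 0.240 M |  | 1.5 h |

- alpha (time / min: target / %, substrate / %): 5.00: 5.2, 83.1; 10.0: 7.3, 76.2; 15.0: 8.3, 70.9; 20.0: 8.8, 68.3

(scatter of a reading: 0.5 percentage points)

- the numbers in the tables scatter with a standard deviation of 0.5 percentage points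
- reactions considered so far: intermediate B <-> intermediate C; intermediate A <-> intermediate B; intermediate D -> side product; partner + intermediate A <-> intermediate D; substrate + partner -> intermediate A; substrate + partner -> intermediate B; substrate + partner -> target

* which of the two there is more of at the end, south (side product / target)
* which of the two there is more of at the end, south-east (side product / target)
* which of the two there is more of at the end, west (side product / target)
* target at the end, in percent of the substrate charged, south
* target at the end, in percent of the substrate charged, south-east
* target at the end, in percent of the substrate charged, west

Reading down the alpha rows, target over substrate gone runs 0.308, 0.307, 0.285, then 0.278. I kept the last row, where the scatter weighs least, and called it s, the target share of the substrate consumed, a selectivity.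

Each substrate taken needs one partner. Multiplying s by the part of the substrate that the partner charge can take gives R, my target reach. It is an estimate carrying the scatter of s, not a hard limit.

In south, partner is the limiting reagent, 0.0600 M against 0.10 M. It can take 60.0% of the substrate, so R is 16.7%. In south-east and west the partner covers the whole substrate charge, so R is 27.8%.

Side product needs a second partner. In south I counted the whole partner charge into the first step, so this reckoning leaves it nothing for a second, and I put target ahead. By the same count south-east has 20.0% of the substrate charge free, less than its target, so I put target ahead there too. By the same count west has 140% free, more than the 72.2% of substrate reckoned to go the other way, and that pool exceeds the target, so I put side product ahead there.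

The forecast named target, target and side product, with target at 15%, 28% and 30%. Its south value stands below mine, on the grounds “partner-limited, about 0.05 M converted”, whereas I counted the whole partner charge. Its west value stands above my 27.8%.

South gave 15.8% of target against 3.09% of side product. South-east gave 25.8% against 15.4%. West gave 28.4% of target against 47.5% of side product. The forecast held, on its choices and, within the tolerance, on its values. South ended with 44% of its substrate and 1.7% of its partner left, so 56.0% of the substrate had gone, not the 60.0% in my reach. Applied to that amount, s gives 15.6%, beside the 15.8% found.

    intermediate B ⇌ intermediate C (K = 0.560, k = 0.00530 s⁻¹)
    intermediate A ⇌ intermediate B (K = 31.0, k = 1.10 × 10⁻⁵ s⁻¹)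
    intermediate D → side product (k = 0.00210 s⁻¹)
    partner + intermediate A ⇌ intermediate D (K = 6.80 M⁻¹, k = 0.00280 M⁻¹ s⁻¹)
    substrate + partner → intermediate A (k = 0.00890 M⁻¹ s⁻¹)
    substrate + partner → intermediate B (k = 1.80 × 10⁻⁴ M⁻¹ s⁻¹)
    substrate + partner → target (k = 0.00360 M⁻¹ s⁻¹)

A neighbour of south, charged with 0.25 M of substrate, has 0.240 equiv of partner, so R there is 6.67%. The computed flask ended with 6.69% of target.

The readings are simulated from invented constants; the scatter is artificial.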